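Ring A (C6–C11) is cut across C8–C9 and C6–C11 into two three-carbon units (spiro[5.5]undecane numbering: ring B C1–C5, spiro C6, ring A C7–C11). C8–C7–C6 comes from 4-acetylcyclohex-2-enone: the spiro carbon C6 is α to the C7 carbonyl and, through C1=C2, γ to the C3 carbonyl of ring B, so the bis(silyl) trienol ether is a vinylogous 1,3-dinucleophile. C9–C10–C11 comes from 3-methoxy-3-methylbutanal, a 1,3-dielectrophile. In one flask an asymmetric Mukaiyama aldol joins C8 to C9 and an SN1 closure joins C6 to the C11 cation, giving ring A, the spiro centre beside the gem-dimethyl carbon and the ring B enone. Bromomethylenation, methyl addition and C9 inversion finish.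

Key step: step 4

Remark: the target is (6S,7S,9R) with a Z exocyclic alkene (Br syn to C2); the BINOL–titanium aldol is assumed to follow the usual sense ((S)-ligand, Si face of the aldehyde, 9R carbinol), and the (R)-ligand would be used without other change if the sense proved opposite.

Step 1
Reactants: 1 (E)-1-methoxy-3-(trimethylsilyloxy)buta-1,3-diene; 2 but-3-en-2-one
Product: 4 4-acetylcyclohex-2-en-1-one (racemic), via Diels–Alder cycloadduct 3 (not isolated)
Conditions: toluene, 60 °C; then dilute HCl, THF, 0 °C
Reagents that add atoms: none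
Why: Diels–Alder reaction in which the nucleophilic CH2 terminus of the silyloxydiene bonds to the β-carbon of the enone, followed by acid hydrolysis of the silyl enol ether and β-elimination of methanol to the enone; C4 forms racemic, which is immaterial because it becomes sp2 in step 2.

Step 2
Reactants: 4 4-acetylcyclohex-2-en-1-one
Product: 5 1-(trimethylsilyloxy)-4-[1-(trimethylsilyloxy)ethenyl]cyclohexa-1,3-diene
Conditions: TMSOTf (2.4 equiv), Et3N (3 equiv), Et2O, 0 °C to rt; pentane extraction, used crude
Reagents that add atoms: trimethylsilyl trifluoromethanesulfonate, C[Si](C)(C)OS(=O)(=O)C(F)(F)F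
Why: Double soft enolisation and O-silylation, as in the one-pot preparation of 1,3-bis(silyloxy)-1,3-dienes from 1,3-dicarbonyl compounds; the C4–H (α to the acetyl, γ to the enone) is lost first and a methyl proton second, which should give the fully conjugated trienol ether under equilibrating conditions.

Step 3
Reactants: 6 3-methoxy-3-methylbutan-1-ol
Product: 7 3-methoxy-3-methylbutanal
Conditions: TEMPO (10 mol %), PhI(OAc)2, CH2Cl2, rt
Reagents that add atoms: none
Why: Nitroxyl-catalysed oxidation of a primary alcohol stops at the aldehyde under near-neutral conditions that avoid β-elimination of methanol.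

Step 4
Reactants: 5 1-(trimethylsilyloxy)-4-[1-(trimethylsilyloxy)ethenyl]cyclohexa-1,3-diene (1.2 equiv); 7 3-methoxy-3-methylbutanal
Product: 9 (6S,9R)-9-hydroxy-11,11-dimethylspiro[5.5]undec-1-ene-3,7-dione, via bis-silylated aldol adduct 8 (not isolated)
Conditions: (S)-BINOL (20 mol %), Ti(OiPr)4 (20 mol %), 4 Å MS, toluene/CH2Cl2, −40 °C; then TMSOTf (30 mol %), CH2Cl2, −78 to −20 °C; then 0.5 M HCl, THF, 0 °C
Reagents that add atoms: none
Why: Proposed new method: the BINOL–Ti(OiPr)4 catalyst promotes a Mukaiyama aldol addition of the terminal enol ether carbon C8 of 5 to aldehyde 7 with silyl transfer (giving 8), then TMSOTf ionises the tertiary methyl ether and the γ-carbon C6 of the surviving silyl dienol ether captures the C11 cation, the silyloxyallyl cation collapsing to the ring B enone and returning the silyl Lewis acid. The closest known reaction types are the Lewis-acid formal [3+3] cyclisation of 1,3-bis(silyloxy)-1,3-dienes with 1,3-dielectrophiles, the BINOL–titanium aldol of such dienes with aldehydes, and the Lewis-acid α-tert-alkylation of silyl enol ethers; the step is their vinylogous combination, not yet shown for a trienol ether closing through its γ-carbon. Ring A closes in a 6-(enolexo)-exo-tet mode at the SN1 limit. C9 is set by the catalyst (Si-face attack, 9R), and C6 by the substrate: in the chair transition state the C9 silyloxy group is equatorial (axial would be syn to a C11 methyl) and the acyl dienol ether reacts s-trans, which places C1 axial and cis to the C9 oxygen (6S). The step needs site selectivity (C8 before C6 because the terminal carbon is the most nucleophilic, and C6 rather than C2 in the closure because only C6 gives a six-membered ring), chemoselectivity (aldehyde before ether, secured by the order of the two Lewis acids) and cation capture faster than proton loss or retro-Prins cleavage (favoured by the intramolecular closure at low temperature).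

Step 5
Reactants: 9 (6S,9R)-9-hydroxy-11,11-dimethylspiro[5.5]undec-1-ene-3,7-dione
Product: 10 (6S,9R)-9-(tert-butyldimethylsilyloxy)-11,11-dimethylspiro[5.5]undec-1-ene-3,7-dione
Conditions: TBSCl, imidazole, DMF, rt
Reagents that add atoms: tert-butyldimethylsilyl chloride, CC(C)(C)[Si](C)(C)Cl
Why: Silylation of the secondary alcohol, which blocks retro-aldol and E1cB pathways of the β-hydroxy ketone in steps 6 and 7 and later locks the ring A chair.

Step 6
Reactants: 10 (6S,9R)-9-(tert-butyldimethylsilyloxy)-11,11-dimethylspiro[5.5]undec-1-ene-3,7-dione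
Product: 11 (6S,9R)-3-[(Z)-bromomethylidene]-9-(tert-butyldimethylsilyloxy)-11,11-dimethylspiro[5.5]undec-1-en-7-one
Conditions: Ph3P(CH2Br)Br (1.5 equiv), NaN(SiMe3)2 (1.4 equiv), THF, −78 °C; then 10, −78 to 0 °C; geometric isomers separated on AgNO3-impregnated silica
Reagents that add atoms: (bromomethyl)triphenylphosphonium bromide, BrC[P+](c1ccccc1)(c1ccccc1)c1ccccc1.[Br-]
Why: Wittig olefination with the α-bromo ylide at the unhindered enone carbonyl (the neopentyl C7 ketone should not compete); the geometry is not substrate-controlled, so both isomers are expected and the Z isomer (Br syn to C2–H) is to be isolated by chromatography.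

Step 7
Reactants: 11 (6S,9R)-3-[(Z)-bromomethylidene]-9-(tert-butyldimethylsilyloxy)-11,11-dimethylspiro[5.5]undec-1-en-7-one
Product: 12 (6S,7S,9R)-3-[(Z)-bromomethylidene]-9-(tert-butyldimethylsilyloxy)-7,11,11-trimethylspiro[5.5]undec-1-en-7-ol
Conditions: MeLi, anhydrous CeCl3, THF, −78 °C; aq. NH4Cl
Reagents that add atoms: methyllithium, [Li]C
Why: 1,2-Addition of a non-basic organocerium reagent; with the C9 silyloxy group equatorial, ring A sits in the chair that holds one C11 methyl axial over the axial face of C7, so methyl should add equatorially from the face syn to C1 and give the axial hydroxyl (7S).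

Step 8
Reactants: 12 (6S,7S,9R)-3-[(Z)-bromomethylidene]-9-(tert-butyldimethylsilyloxy)-7,11,11-trimethylspiro[5.5]undec-1-en-7-ol
Product: 13 (6S,7S,9R)-3-[(Z)-bromomethylidene]-7,11,11-trimethylspiro[5.5]undec-1-ene-7,9-diol (trans-diol)
Conditions: Bu4NF, THF, 0 °C to rt
Reagents that add atoms: none
Why: Fluoride-mediated cleavage of the silyl ether, to which the tertiary alcohol, the diene and the vinyl bromide are inert.

Step 9
Reactants: 13 (6S,7S,9R)-3-[(Z)-bromomethylidene]-7,11,11-trimethylspiro[5.5]undec-1-ene-7,9-diol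
Product: 14 (6S,7S)-3-[(Z)-bromomethylidene]-7-hydroxy-7,11,11-trimethylspiro[5.5]undec-1-en-9-one
Conditions: Dess–Martin periodinane, NaHCO3, CH2Cl2, 0 °C
Reagents that add atoms: none
Why: Hypervalent-iodine oxidation of the secondary alcohol only; the buffered, non-basic medium should avoid retro-aldol cleavage or dehydration of the β-hydroxy ketone.

Step 10
Reactants: 14 (6S,7S)-3-[(Z)-bromomethylidene]-7-hydroxy-7,11,11-trimethylspiro[5.5]undec-1-en-9-one
Product: 15 (6S,7S,9S)-3-[(Z)-bromomethylidene]-7,11,11-trimethylspiro[5.5]undec-1-ene-7,9-diol (cis-diol)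
Conditions: LiBH(s-Bu)3, THF, −78 °C; aq. NH4Cl
Reagents that add atoms: none
Why: Bulky-hydride reduction; axial approach is blocked by the syn-axial C11 methyl and C7 hydroxyl groups, so hydride should add equatorially and give the axial 9S alcohol, cis to the C7 hydroxyl.

Step 11
Reactants: 15 (6S,7S,9S)-3-[(Z)-bromomethylidene]-7,11,11-trimethylspiro[5.5]undec-1-ene-7,9-diol
Product: 16 (6S,7S,9R)-9-bromo-3-[(Z)-bromomethylidene]-7,11,11-trimethylspiro[5.5]undec-1-en-7-ol
Conditions: CBr4, PPh3, CH2Cl2, 0 °C to rt
Reagents that add atoms: carbon tetrabromide, BrC(Br)(Br)Br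
Why: Appel reaction; the secondary alcohol should be activated in preference to the hindered tertiary one, and bromide displaces the axial oxyphosphonium group by SN2 with inversion to give the equatorial 9R bromide.

Compound list
1 | (E)-1-methoxy-3-(trimethylsilyloxy)buta-1,3-diene | CO/C=C/C(=C)O[Si](C)(C)C | starting material
2 | but-3-en-2-one (methyl vinyl ketone) | CC(=O)C=C | starting material
3 | 4-acetyl-3-methoxy-1-(trimethylsilyloxy)cyclohex-1-ene (cycloadduct, diastereomer mixture) | COC1C=C(O[Si](C)(C)C)CCC1C(C)=O | intermediate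
4 | 4-acetylcyclohex-2-en-1-one (racemic) | CC(=O)C1CCC(=O)C=C1 | intermediate
5 | 1-(trimethylsilyloxy)-4-[1-(trimethylsilyloxy)ethenyl]cyclohexa-1,3-diene | C=C(O[Si](C)(C)C)C1=CC=C(O[Si](C)(C)C)CC1 | intermediate
6 | 3-methoxy-3-methylbutan-1-ol | COC(C)(C)CCO | starting material
7 | 3-methoxy-3-methylbutanal | COC(C)(C)CC=O | intermediate
8 | (3R)-5-methoxy-5-methyl-3-(trimethylsilyloxy)-1-[4-(trimethylsilyloxy)cyclohexa-1,3-dien-1-yl]hexan-1-one | COC(C)(C)C[C@@H](O[Si](C)(C)C)CC(=O)C1=CC=C(O[Si](C)(C)C)CC1 | intermediate
9 | (6S,9R)-9-hydroxy-11,11-dimethylspiro[5.5]undec-1-ene-3,7-dione (C9–OH cis to C1 on ring A) | CC1(C)C[C@@H](O)CC(=O)[C@@]12C=CC(=O)CC2 | intermediate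
10 | (6S,9R)-9-(tert-butyldimethylsilyloxy)-11,11-dimethylspiro[5.5]undec-1-ene-3,7-dione | CC1(C)C[C@@H](O[Si](C)(C)C(C)(C)C)CC(=O)[C@@]12C=CC(=O)CC2 | intermediate
11 | (6S,9R)-3-[(Z)-bromomethylidene]-9-(tert-butyldimethylsilyloxy)-11,11-dimethylspiro[5.5]undec-1-en-7-one (Br syn to C2) | CC1(C)C[C@@H](O[Si](C)(C)C(C)(C)C)CC(=O)[C@@]12C=C/C(=C\Br)CC2 | intermediate
12 | (6S,7S,9R)-3-[(Z)-bromomethylidene]-9-(tert-butyldimethylsilyloxy)-7,11,11-trimethylspiro[5.5]undec-1-en-7-ol | CC1(C)C[C@@H](O[Si](C)(C)C(C)(C)C)C[C@](C)(O)[C@@]12C=C/C(=C\Br)CC2 | intermediate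
13 | (6S,7S,9R)-3-[(Z)-bromomethylidene]-7,11,11-trimethylspiro[5.5]undec-1-ene-7,9-diol (trans-diol) | CC1(C)C[C@@H](O)C[C@](C)(O)[C@@]12C=C/C(=C\Br)CC2 | intermediate
14 | (6S,7S)-3-[(Z)-bromomethylidene]-7-hydroxy-7,11,11-trimethylspiro[5.5]undec-1-en-9-one | CC1(C)CC(=O)C[C@](C)(O)[C@@]12C=C/C(=C\Br)CC2 | intermediate
15 | (6S,7S,9S)-3-[(Z)-bromomethylidene]-7,11,11-trimethylspiro[5.5]undec-1-ene-7,9-diol (cis-diol) | CC1(C)C[C@H](O)C[C@](C)(O)[C@@]12C=C/C(=C\Br)CC2 | intermediate
16 | (6S,7S,9R)-9-bromo-3-[(Z)-bromomethylidene]-7,11,11-trimethylspiro[5.5]undec-1-en-7-ol | CC1(C)C[C@@H](Br)C[C@](C)(O)[C@@]12C=C/C(=C\Br)CC2 | target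

Total step count: 11. Longest linear sequence: 10 steps (steps 1, 2 and 4 to 11).

Steps most likely to fail

Step 4 (proposed new method). The tertiary cation may be lost by proton elimination or retro-Prins cleavage before C6 captures it. The silyl dienol ether may be protodesilylated before the closure, the chiral titanium catalyst may not turn over with this trienol ether, and the facial selectivity at C6 may be low. The fallback separates the two bond formations and uses known reactions only. It sets out from 5 and 7: the BINOL–Ti(OiPr)4 Mukaiyama aldol is run alone and worked up with dilute acid to give 4-[(3R)-3-hydroxy-5-methoxy-5-methylhexanoyl]cyclohex-2-en-1-one F1. The alcohol is protected (TBSCl, imidazole) as 4-[(3R)-3-(tert-butyldimethylsilyloxy)-5-methoxy-5-methylhexanoyl]cyclohex-2-en-1-one F2. The nucleophile is then regenerated by soft enolisation (TBSOTf, Et3N) as (3R)-3-(tert-butyldimethylsilyloxy)-1-[4-(tert-butyldimethylsilyloxy)cyclohexa-1,3-dien-1-yl]-5-methoxy-5-methylhexan-1-one F3, and TiCl4 in CH2Cl2 at −78 °C effects the Lewis-acid tert-alkylation of the silyl dienol ether through its γ-carbon. The fallback comes back to the route at 10.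

Step 6. The olefination has no control element for the alkene geometry, and a kinetic bias toward bromine syn to C4 is possible; the basic ylide may also enolise the enone. The fallback sets out from 10: dibromomethylenation (CBr4, PPh3, toluene, heat) gives (6S,9R)-9-(tert-butyldimethylsilyloxy)-3-(dibromomethylidene)-11,11-dimethylspiro[5.5]undec-1-en-7-one F4, which has no geometric isomers. Hydrogenolysis with Bu3SnH and Pd(PPh3)4 (zerovalent palladium) then removes one bromine; by analogy with 1,1-dibromo-1,3-dienes, oxidative addition should prefer the C–Br bond anti to the conjugated C1=C2 unit, leaving the bromine syn to C2. The fallback comes back to the route at 11.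

Step 11. E2 elimination from the axial oxyphosphonium ion, which is flanked by two syn-axial groups, may compete with substitution, and the tertiary alcohol may ionise or dehydrate. The fallback sets out from 15: both hydroxyls are tied up (MeC(OMe)3, pyridinium p-toluenesulfonate) as the cyclic methyl orthoacetate of diol 15 F5. Me3SiBr then generates the 1,3-dioxan-2-ylium ion, which bromide should open at the secondary carbon by SN2 with inversion to give (6S,7S,9R)-9-bromo-3-[(Z)-bromomethylidene]-7,11,11-trimethylspiro[5.5]undec-1-en-7-yl acetate F6. The tertiary acetate is removed with i-Bu2AlH at −78 °C, and the fallback comes back to the route at 16.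

Further compounds
F1 | step 4 | 4-[(3R)-3-hydroxy-5-methoxy-5-methylhexanoyl]cyclohex-2-en-1-one (C4 epimers) | COC(C)(C)C[C@@H](O)CC(=O)C1C=CC(=O)CC1
F2 | step 4 | 4-[(3R)-3-(tert-butyldimethylsilyloxy)-5-methoxy-5-methylhexanoyl]cyclohex-2-en-1-one | COC(C)(C)C[C@@H](O[Si](C)(C)C(C)(C)C)CC(=O)C1C=CC(=O)CC1
F3 | step 4 | (3R)-3-(tert-butyldimethylsilyloxy)-1-[4-(tert-butyldimethylsilyloxy)cyclohexa-1,3-dien-1-yl]-5-methoxy-5-methylhexan-1-one | COC(C)(C)C[C@@H](O[Si](C)(C)C(C)(C)C)CC(=O)C1=CC=C(O[Si](C)(C)C(C)(C)C)CC1
F4 | step 6 | (6S,9R)-9-(tert-butyldimethylsilyloxy)-3-(dibromomethylidene)-11,11-dimethylspiro[5.5]undec-1-en-7-one | CC1(C)C[C@@H](O[Si](C)(C)C(C)(C)C)CC(=O)[C@@]12C=CC(=C(Br)Br)CC2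
F5 | step 11 | cyclic methyl orthoacetate of diol 15 (2-methoxy-2-methyl-1,3-dioxane bridging the C7 and C9 oxygens) | CC1(C)C[C@H](O3)C[C@](C)(OC3(C)OC)[C@@]12C=C/C(=C\Br)CC2
F6 | step 11 | (6S,7S,9R)-9-bromo-3-[(Z)-bromomethylidene]-7,11,11-trimethylspiro[5.5]undec-1-en-7-yl acetate | CC1(C)C[C@@H](Br)C[C@](C)(OC(C)=O)[C@@]12C=C/C(=C\Br)CC2
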